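## Retrosynthetic overview

1. Last disconnection: the depside ester C(acyl)–O(aryl) bond. This gives an unprotected ring A tetraol and an activated ester of orsellinic acid (ring B).
2. The ring A tetraol comes from hydride reduction of dimethyl 3,5-dihydroxy-4-prenylphthalate.
3. Ring A is the only ring built. It is made by Diels–Alder/aromatisation of a 2-prenyl-1,3-bis(silyloxy)diene with dimethyl acetylenedicarboxylate, which fixes all six substituent positions at once.
4. The diene comes from methyl acetoacetate and prenyl bromide.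
5. Order: ring B is bought, ring A is formed in step 2, and the two rings are joined in the last step.

Assumption: the target SMILES has no stereocentre and no E/Z-isomeric double bond. The compound is therefore achiral and needs no enantioselective step. The two transient stereocentres on the way are racemic and disappear on aromatisation.

## Route

Step 1
Reactants: 1 methyl acetoacetate; 2 prenyl bromide (1-bromo-3-methylbut-2-ene)
Product: 3 methyl 2-acetyl-5-methylhex-4-enoate (racemic)
Conditions: 1 (1.3 equiv), 2 (1.0 equiv), K2CO3 (1.5 equiv), acetone, reflux, 12 h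
Reagents that add atoms: none
Why: Acetoacetic ester alkylation, an SN2 reaction of the stabilised enolate on a primary allylic bromide, in which the excess of 1 suppresses dialkylation.

Step 2
Reactants: 3 methyl 2-acetyl-5-methylhex-4-enoate; 4 dimethyl acetylenedicarboxylate
Product: 7 dimethyl 3,5-dihydroxy-4-(3-methylbut-2-en-1-yl)phthalate, via bis(silyloxy)diene 5 (not isolated), via cyclohexadiene cycloadduct 6 (not isolated)
Conditions: Me3SiOTf (2.3 equiv), Et3N (3.0 equiv), Et2O, 0 °C → rt; decant from the ammonium triflate, concentrate; 4 (1.2 equiv), toluene, 0 → 60 °C; then 1 M aq. HCl/THF, rt, 30 min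
Reagents that add atoms: trimethylsilyl triflate, C[Si](C)(C)OS(=O)(=O)C(F)(F)F (its Me3Si groups are present only in 5 and 6 and are gone in 7)
Why: Diels–Alder benzannulation of a Chan-type 1,3-bis(silyloxy)diene with a symmetrical alkyne, so there is no regiochemical issue, the prenyl group on diene C2 ends up between the two oxygenated carbons, and hydrolysis of the mixed silyl ketal expels MeOH to drive aromatisation.

Step 3
Reactants: 7 dimethyl 3,5-dihydroxy-4-(3-methylbut-2-en-1-yl)phthalate
Product: 8 4,5-bis(hydroxymethyl)-2-(3-methylbut-2-en-1-yl)benzene-1,3-diol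
Conditions: LiAlH4 (6 equiv), THF, Ar, 0 °C → rt, 3 h; aq. potassium sodium tartrate (KNaC4H4O6) work-up at 0 °C, pH about 7; no acid; use within a day
Reagents that add atoms: none
Why: Hydride reduction of both esters to alcohols, in which the aluminium phenoxide formed first can deliver hydride to the neighbouring ester, the isolated trisubstituted alkene is inert, and keeping at or below rt avoids quinone-methide over-reduction to a methyl group.

Step 4
Reactants: 9 orsellinic acid (2,4-dihydroxy-6-methylbenzoic acid)
Product: 10 pentafluorophenyl 2,4-dihydroxy-6-methylbenzoate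
Conditions: C6F5OH (1.2 equiv), DCC (1.05 equiv), EtOAc, 0 °C → rt, 6 h; filter, crystallise
Reagents that add atoms: pentafluorophenol, Oc1c(F)c(F)c(F)c(F)c1F
Why: Carbodiimide active-ester formation in which the acidic C6F5OH captures the O-acylisourea, the hydrogen-bonded 2-OH and the weakly nucleophilic 4-OH do not compete without base or acyl-transfer catalyst, and rt avoids decarboxylation.

Step 5
Reactants: 8 4,5-bis(hydroxymethyl)-2-(3-methylbut-2-en-1-yl)benzene-1,3-diol; 10 pentafluorophenyl 2,4-dihydroxy-6-methylbenzoate
Product: 12 3-hydroxy-4,5-bis(hydroxymethyl)-2-(3-methylbut-2-en-1-yl)phenyl 2,4-dihydroxy-6-methylbenzoate (target), via oxoketene 11 (not isolated)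
Conditions: 8 (1.2 equiv), KN(SiMe3)2 (2.4 equiv), degassed THF/DMF 4:1, −40 °C, 15 min; 10 (1.0 equiv) in THF added over 1 h; −40 °C → rt, 4 h; AcOH (2.4 equiv), 0 °C, then pH 6 phosphate buffer; chromatography without MeOH
Reagents that add atoms: none
Why: Proposed new method: protecting-group-free depside esterification by dissociative (E1cB) acyl transfer, in which the bis-phenoxide of 8 takes a phenolic proton from 10, the donor phenoxide expels C6F5O− (pKa about 5.5) to give the unhindered sp-hybridised oxoketene 11 and so bypasses the blocked addition–elimination path at the 2,6-disubstituted carbonyl, and 11 is captured by the remaining mono-phenoxide of 8, the only strong nucleophile present (the benzylic OH groups stay neutral, being roughly nine pK units less acidic in THF/DMF, and the phenoxides of 10 and 12 are conjugated to a carbonyl and far less nucleophilic); the oxygen flanked by H and prenyl should win over the oxygen flanked by prenyl and CH2OH because attack on a ketene occurs in the plane of its ortho substituents and the hindered phenoxide is also hydrogen-bonded to its neighbouring CH2OH, while the ester once formed cannot migrate (meta geometry to every other OH) and re-ionises orders of magnitude more slowly because its leaving group has pKa near 10; the closest known reaction types are the E1cB hydrolysis of activated aryl 4-hydroxybenzoates through p-oxoketenes, the trapping of photogenerated o-quinoketenes from benzodioxinones by alcohols, and phenoxide-selective Schotten–Baumann acylation.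

## Compound list

1 | methyl acetoacetate | CC(=O)CC(=O)OC | starting material
2 | prenyl bromide (1-bromo-3-methylbut-2-ene) | CC(C)=CCBr | starting material
3 | methyl 2-acetyl-5-methylhex-4-enoate (racemic) | CC(=O)C(CC=C(C)C)C(=O)OC | intermediate
4 | dimethyl acetylenedicarboxylate | COC(=O)C#CC(=O)OC | starting material
5 | 1-methoxy-2-(3-methylbut-2-en-1-yl)-1,3-bis(trimethylsilyloxy)buta-1,3-diene (E/Z mixture at the ketene acetal, not isolated) | C=C(O[Si](C)(C)C)C(CC=C(C)C)=C(OC)O[Si](C)(C)C | intermediate
6 | dimethyl 3-methoxy-4-(3-methylbut-2-en-1-yl)-3,5-bis(trimethylsilyloxy)cyclohexa-1,4-diene-1,2-dicarboxylate (racemic, not isolated) | COC1(O[Si](C)(C)C)C(CC=C(C)C)=C(O[Si](C)(C)C)CC(C(=O)OC)=C1C(=O)OC | intermediate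
7 | dimethyl 3,5-dihydroxy-4-(3-methylbut-2-en-1-yl)phthalate | COC(=O)c1cc(O)c(CC=C(C)C)c(O)c1C(=O)OC | intermediate
8 | 4,5-bis(hydroxymethyl)-2-(3-methylbut-2-en-1-yl)benzene-1,3-diol | CC(C)=CCc1c(O)cc(CO)c(CO)c1O | intermediate
9 | orsellinic acid (2,4-dihydroxy-6-methylbenzoic acid) | Cc1cc(O)cc(O)c1C(=O)O | starting material
10 | pentafluorophenyl 2,4-dihydroxy-6-methylbenzoate | Cc1cc(O)cc(O)c1C(=O)Oc1c(F)c(F)c(F)c(F)c1F | intermediate
11 | 3-hydroxy-5-methyl-6-(oxomethylidene)cyclohexa-2,4-dien-1-one (oxoketene, drawn as the ortho tautomer, not isolated) | O=C=C1C(=O)C=C(O)C=C1C | intermediate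
12 | 3-hydroxy-4,5-bis(hydroxymethyl)-2-(3-methylbut-2-en-1-yl)phenyl 2,4-dihydroxy-6-methylbenzoate (achiral) | CC(C)=CCc1c(OC(=O)c2c(C)cc(O)cc2O)cc(CO)c(CO)c1O | target

## Step count and risks

Total step count: 5.
Longest linear sequence: 4 (steps 1, 2, 3, 5).

**Most likely to fail, first: step 5 (the proposed new step).**
- The oxoketene may be captured by the phenoxide of 10 or of 12, giving oligodepsides.
- It may be captured by the hindered phenoxide, followed by acyl shift to the neighbouring CH2OH.
- It may be captured by a neutral CH2OH.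

The fallback uses known protecting-group chemistry. It sets out from 8 and 9 and comes back at 12.
- Compound 8 is persilylated (TBSCl, imidazole, DMF) to the tetrakis(tert-butyldimethylsilyl) ether F1.
- The two aryl silyl ethers are cleaved selectively (Cs2CO3, DMF/H2O 10:1, rt). This gives 4,5-bis(tert-butyldimethylsilyloxymethyl)-2-prenylbenzene-1,3-diol F2.
- In parallel, 9 is silylated (TBSCl 2.2 equiv, imidazole) to tert-butyldimethylsilyl 4-(tert-butyldimethylsilyloxy)-2-hydroxy-6-methylbenzoate F3.
- The silyl ester of F3 is hydrolysed (K2CO3, aq. THF, 0 °C) to 4-(tert-butyldimethylsilyloxy)-2-hydroxy-6-methylbenzoic acid F4.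
- Standard carbodiimide depside coupling of F4 with F2 (DCC, toluene, rt) acylates the less hindered phenol and gives the tris-silylated depside F5.
- Et3N·3HF in THF removes all three silyl groups to give 12.

**Second: step 3.**
- The ester next to the 3-OH is conjugated to two phenoxides, so reduction may stall at the hydroxyphthalide stage.
- Forcing conditions risk quinone-methide over-reduction.
- The 2,4-dihydroxybenzyl alcohol motif of 8 is acid-sensitive on work-up.

The fallback takes the phenoxides out of play. It sets out from 7 and comes back at 8.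
- Compound 7 is silylated (TBSOTf, 2,6-lutidine, CH2Cl2) to dimethyl 3,5-bis(tert-butyldimethylsilyloxy)-4-prenylphthalate F6.
- F6 is reduced with i-Bu2AlH (5 equiv, CH2Cl2, −78 → 0 °C) to [3,5-bis(tert-butyldimethylsilyloxy)-4-prenyl-1,2-phenylene]dimethanol F7.
- F7 is desilylated with Bu4NF/AcOH (THF, 0 °C) to 8. Any aryl-to-benzyl silyl shift in F7 is harmless because all silicon is removed.

**Third: step 2.**
- One-pot double silylation of an α-substituted keto ester may be incomplete.
- The crowded diene may add sluggishly to 4.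

The fallback installs the prenyl group after the ring is made. It sets out from 1 and 4 and comes back at 7.
- Compound 1 is converted (Me3SiOTf, Et3N, Et2O) to the parent 1-methoxy-1,3-bis(trimethylsilyloxy)buta-1,3-diene F8.
- Cycloaddition of F8 with 4 and acidic work-up give dimethyl 3,5-dihydroxyphthalate F9.
- Iodination between the two hydroxyls (I2, NaHCO3, THF/H2O, 0 °C) gives dimethyl 3,5-dihydroxy-4-iodophthalate F10.
- Stille coupling of F10 with tributyl(3-methylbut-2-en-1-yl)stannane (Pd(PPh3)4, LiCl, DMF, 80 °C) gives 7.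

## Further compounds

F1 | step 5 | tetrakis(tert-butyldimethylsilyl) ether of 8 | CC(C)=CCc1c(O[Si](C)(C)C(C)(C)C)cc(CO[Si](C)(C)C(C)(C)C)c(CO[Si](C)(C)C(C)(C)C)c1O[Si](C)(C)C(C)(C)C
F2 | step 5 | 4,5-bis(tert-butyldimethylsilyloxymethyl)-2-(3-methylbut-2-en-1-yl)benzene-1,3-diol | CC(C)=CCc1c(O)cc(CO[Si](C)(C)C(C)(C)C)c(CO[Si](C)(C)C(C)(C)C)c1O
F3 | step 5 | tert-butyldimethylsilyl 4-(tert-butyldimethylsilyloxy)-2-hydroxy-6-methylbenzoate | Cc1cc(O[Si](C)(C)C(C)(C)C)cc(O)c1C(=O)O[Si](C)(C)C(C)(C)C
F4 | step 5 | 4-(tert-butyldimethylsilyloxy)-2-hydroxy-6-methylbenzoic acid | Cc1cc(O[Si](C)(C)C(C)(C)C)cc(O)c1C(=O)O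
F5 | step 5 | tris(tert-butyldimethylsilyl)-protected depside | CC(C)=CCc1c(OC(=O)c2c(C)cc(O[Si](C)(C)C(C)(C)C)cc2O)cc(CO[Si](C)(C)C(C)(C)C)c(CO[Si](C)(C)C(C)(C)C)c1O
F6 | step 3 | dimethyl 3,5-bis(tert-butyldimethylsilyloxy)-4-(3-methylbut-2-en-1-yl)phthalate | COC(=O)c1cc(O[Si](C)(C)C(C)(C)C)c(CC=C(C)C)c(O[Si](C)(C)C(C)(C)C)c1C(=O)OC
F7 | step 3 | [3,5-bis(tert-butyldimethylsilyloxy)-4-(3-methylbut-2-en-1-yl)-1,2-phenylene]dimethanol | CC(C)=CCc1c(O[Si](C)(C)C(C)(C)C)cc(CO)c(CO)c1O[Si](C)(C)C(C)(C)C
F8 | step 2 | 1-methoxy-1,3-bis(trimethylsilyloxy)buta-1,3-diene | C=C(O[Si](C)(C)C)C=C(OC)O[Si](C)(C)C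
F9 | step 2 | dimethyl 3,5-dihydroxyphthalate | COC(=O)c1cc(O)cc(O)c1C(=O)OC
F10 | step 2 | dimethyl 3,5-dihydroxy-4-iodophthalate | COC(=O)c1cc(O)c(I)c(O)c1C(=O)OC
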